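**Retrosynthetic overview** (azulene locants, ring ketone = C4)

1. The vanillate is attached last to the secondary C8 hydroxyl of the hydroazulenone diol; the seven-membered ring of that diol is opened at C5–C6 (Pd-catalysed α-alkenylation of a C4 methyl ketone by a 2-bromoallyl group, then conjugation).
2. The C8 carbinol comes from a C8 ketone by chelation-controlled reduction, the C1 carbinol from isopropyl addition to a cyclopentanone, and the C4 acetyl group from a 1-silylvinyl group.
3. Key disconnection: C4–C3a and C8–C8a are formed together by a three-component conjugate addition–aldol coupling of 3-methylcyclopent-2-en-1-one, a 1-silylvinyl aluminium reagent and 3-bromobut-3-enal.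
4. Enabling feature: in the five-membered ring the tertiary carbinol C1 (a latent C=O), the ring-fusion CH C8a and the quaternary C3a–CH3 are the carbonyl, α- and β-carbons of 3-methylcyclopent-2-enone; the C4 ketone on C3a is a 1,4-dicarbonyl (acyl-anion conjugate addition) retron and the C8 carbinol on C8a is an aldol retron.
5. Ring order: the five-membered ring is present from the start; the seven-membered ring is closed late at C5–C6, remote from both fusion atoms, so the trans fusion set in the key step is kept.

Key step: step 2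

Remark (assumption): C1 = carbinol carbon bearing isopropyl, C3a = quaternary methyl carbon, C8 = ester-bearing carbon, C8a = ring-fusion CH. Compounds 7 and 8 are drawn as the expected major carbinol epimer; any minor epimer converges in step 4.

**Step 1**
Reactants: 1 3-bromobut-3-en-1-ol
Product: 2 3-bromobut-3-enal
Conditions: Dess–Martin periodinane, CH2Cl2, 0 °C to rt; used at once
Reagents that add atoms: none
Why: Dess–Martin oxidation stops at the aldehyde under near-neutral conditions, which should avoid isomerisation of the β,γ-unsaturated aldehyde into conjugation.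

**Step 2**
Reactants: 3 ethynyltrimethylsilane; 4 3-methylcyclopent-2-en-1-one; 2 3-bromobut-3-enal
Product: 7 (2S,3S)-2-[(1S)-3-bromo-1-hydroxybut-3-en-1-yl]-3-methyl-3-[1-(trimethylsilyl)ethenyl]cyclopentan-1-one, via silylvinyl alane 5 (not isolated), via aluminium enolate 6 (not isolated)
Conditions: 3, iBu2AlH, hexanes/THF, 55 °C; then 4, CuCl2·2H2O (5 mol %), chiral sulfonate-bearing imidazolinium salt (NHC precursor, 5 mol %), THF, −78 °C; then 2, −78 to −40 °C; aq. Rochelle salt
Reagents that add atoms: none
Why: iBu2AlH adds across the silylalkyne with aluminium on the silicon-bearing carbon to give alane 5; the chiral NHC–copper catalyst transfers its alkenyl group to the β-carbon of enone 4 (bond C4–C3a, quaternary centre), and the resulting aluminium enolate 6 adds through its α-carbon to aldehyde 2 (bond C8–C8a). The closest known reaction types are the NHC–copper-catalysed enantioselective conjugate addition of silicon-substituted vinylaluminium reagents to β-substituted cyclopentenones and the three-component conjugate addition–aldol coupling of cyclopentenones. No ring is closed here; the seven-membered ring is closed in step 8 at C5–C6, away from both fusion atoms, which is what permits a trans ring fusion. C3a (S) is set by the ligand, whose enantiomer is chosen for that enone face; C8a is set by the substrate, because the aldehyde should approach the enolate anti to the bulky 1-silylvinyl group and syn to the methyl group, placing the C8 and C4 branches trans. The carbinol centre follows from the closed aldol transition state (anti expected) and is reset in steps 4 and 5. The step needs 1,4- over 1,2-addition (copper catalysis), alkenyl over isobutyl transfer (the sp2 group migrates preferentially) and aldol addition over enolisation of the aldehyde (weakly basic aluminium enolate, low temperature, no excess alane).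

**Step 3**
Reactants: 7 (2S,3S)-2-[(1S)-3-bromo-1-hydroxybut-3-en-1-yl]-3-methyl-3-[1-(trimethylsilyl)ethenyl]cyclopentan-1-one
Product: 8 (1R,2S,3S)-2-[(1S)-3-bromo-1-hydroxybut-3-en-1-yl]-3-methyl-1-(propan-2-yl)-3-[1-(trimethylsilyl)ethenyl]cyclopentan-1-ol
Conditions: iPrMgCl (3 equiv), anhydrous CeCl3, THF, −78 to 0 °C
Reagents that add atoms: isopropylmagnesium chloride, CC(C)[Mg]Cl
Why: Organocerium addition (Imamoto conditions) suppresses enolisation and β-hydride reduction, and the nucleophile should attack the cyclopentanone face anti to the adjacent C2 side chain, giving the tertiary alcohol cis to that chain (1R).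

**Step 4**
Reactants: 8 (1R,2S,3S)-2-[(1S)-3-bromo-1-hydroxybut-3-en-1-yl]-3-methyl-1-(propan-2-yl)-3-[1-(trimethylsilyl)ethenyl]cyclopentan-1-ol
Product: 9 4-bromo-1-[(1R,2R,5S)-2-hydroxy-5-methyl-2-(propan-2-yl)-5-[1-(trimethylsilyl)ethenyl]cyclopentyl]pent-4-en-1-one
Conditions: Dess–Martin periodinane, CH2Cl2, 0 °C
Reagents that add atoms: none
Why: Dess–Martin oxidation touches only the secondary carbinol and erases its aldol-derived configuration under neutral conditions; the α-centre keeps the thermodynamically preferred arrangement (acyl group cis to methyl and hydroxyl, trans to isopropyl and silylvinyl).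

**Step 5**
Reactants: 9 4-bromo-1-[(1R,2R,5S)-2-hydroxy-5-methyl-2-(propan-2-yl)-5-[1-(trimethylsilyl)ethenyl]cyclopentyl]pent-4-en-1-one
Product: 10 (1R,2S,3S)-2-[(1R)-3-bromo-1-hydroxybut-3-en-1-yl]-3-methyl-1-(propan-2-yl)-3-[1-(trimethylsilyl)ethenyl]cyclopentan-1-ol
Conditions: Et2BOMe, THF/MeOH (4:1), −78 °C; NaBH4, −78 °C; aq. work-up, then MeOH co-evaporation (boron leaves as Et2BOMe)
Reagents that add atoms: none
Why: Narasaka–Prasad reduction: Et2BOMe ties the tertiary hydroxyl and the ketone into a six-membered boron chelate cis-fused to the cyclopentane, and external hydride should attack the face remote from the angular methyl group, giving the (R)-carbinol.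

**Step 6**
Reactants: 10 (1R,2S,3S)-2-[(1R)-3-bromo-1-hydroxybut-3-en-1-yl]-3-methyl-1-(propan-2-yl)-3-[1-(trimethylsilyl)ethenyl]cyclopentan-1-ol
Product: 11 (1R,2S,3S)-2-[(1R)-3-bromo-1-hydroxybut-3-en-1-yl]-3-methyl-1-(propan-2-yl)-3-[2-(trimethylsilyl)oxiran-2-yl]cyclopentan-1-ol (both epimers at the oxirane carbon)
Conditions: mCPBA, CH2Cl2, 0 °C to rt
Reagents that add atoms: mCPBA, OOC(=O)c1cccc(Cl)c1
Why: Prilezhaev epoxidation should select the 1,1-disubstituted vinylsilane over the electron-poor 2-bromoalkene; the new oxirane centre is destroyed in step 7, so its configuration does not matter.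

**Step 7**
Reactants: 11 (1R,2S,3S)-2-[(1R)-3-bromo-1-hydroxybut-3-en-1-yl]-3-methyl-1-(propan-2-yl)-3-[2-(trimethylsilyl)oxiran-2-yl]cyclopentan-1-ol
Product: 12 1-[(1S,2S,3R)-2-[(1R)-3-bromo-1-hydroxybut-3-en-1-yl]-3-hydroxy-1-methyl-3-(propan-2-yl)cyclopentyl]ethan-1-one
Conditions: H2SO4 (10% aq.), MeOH, rt
Reagents that add atoms: none
Why: Acid hydrolysis of the α,β-epoxysilane (ring opening by water, then Peterson-type loss of Me3SiOH to the enol) unmasks the methyl ketone at the carbon that bore silicon; the vinyl bromide and the tertiary alcohol should tolerate dilute acid at room temperature.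

**Step 8**
Reactants: 12 1-[(1S,2S,3R)-2-[(1R)-3-bromo-1-hydroxybut-3-en-1-yl]-3-hydroxy-1-methyl-3-(propan-2-yl)cyclopentyl]ethan-1-one
Product: 14 (1R,3aS,8R,8aS)-1,8-dihydroxy-3a,6-dimethyl-1-(propan-2-yl)-2,3,3a,7,8,8a-hexahydroazulen-4(1H)-one, via exocyclic methylene ketone 13 (not isolated)
Conditions: Pd(PPh3)4 (10 mol %), KOPh, THF, 70 °C; then DBU (cat.), CH2Cl2, rt
Reagents that add atoms: none
Why: Palladium-catalysed intramolecular α-alkenylation of a ketone enolate by a 2-bromoalkene (oxidative addition of zerovalent palladium, enolisation at the only enolisable position because the other α-carbon is quaternary, C–C reductive elimination) closes the seven-membered ring at C5–C6, and DBU moves the exocyclic double bond into conjugation; no stereocentre is touched.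

**Step 9**
Reactants: 14 (1R,3aS,8R,8aS)-1,8-dihydroxy-3a,6-dimethyl-1-(propan-2-yl)-2,3,3a,7,8,8a-hexahydroazulen-4(1H)-one; 15 4-(acetyloxy)-3-methoxybenzoic acid
Product: 16 (1R,3aS,8R,8aS)-1-hydroxy-3a,6-dimethyl-4-oxo-1-(propan-2-yl)-1,2,3,3a,4,7,8,8a-octahydroazulen-8-yl 4-(acetyloxy)-3-methoxybenzoate
Conditions: DCC, DMAP, CH2Cl2, 0 °C to rt
Reagents that add atoms: none
Why: Steglich esterification should acylate the secondary C8 hydroxyl with retention while the hindered tertiary C1 hydroxyl stays free.

**Step 10**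
Reactants: 16 (1R,3aS,8R,8aS)-1-hydroxy-3a,6-dimethyl-4-oxo-1-(propan-2-yl)-1,2,3,3a,4,7,8,8a-octahydroazulen-8-yl 4-(acetyloxy)-3-methoxybenzoate
Product: 17 (1R,3aS,8R,8aS)-1-hydroxy-3a,6-dimethyl-4-oxo-1-(propan-2-yl)-1,2,3,3a,4,7,8,8a-octahydroazulen-8-yl 4-hydroxy-3-methoxybenzoate (target)
Conditions: pyrrolidine (1.1 equiv), CH2Cl2, 0 °C
Reagents that add atoms: none
Why: Aminolysis of the aryl acetate is far faster than attack on the hindered alkyl benzoate or conjugate addition to the β,β-disubstituted enone, so the phenol should be released selectively.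

**Compound list**

1 | 3-bromobut-3-en-1-ol | OCCC(Br)=C | starting material
2 | 3-bromobut-3-enal | O=CCC(Br)=C | intermediate
3 | ethynyltrimethylsilane | C#C[Si](C)(C)C | starting material
4 | 3-methylcyclopent-2-en-1-one | CC1=CC(=O)CC1 | starting material
5 | diisobutyl[1-(trimethylsilyl)ethenyl]alumane | C=C([Si](C)(C)C)[Al](CC(C)C)CC(C)C | intermediate
6 | diisobutylaluminium (3S)-3-methyl-3-[1-(trimethylsilyl)ethenyl]cyclopent-1-en-1-olate | C=C([Si](C)(C)C)[C@@]1(C)CCC(O[Al](CC(C)C)CC(C)C)=C1 | intermediate
7 | (2S,3S)-2-[(1S)-3-bromo-1-hydroxybut-3-en-1-yl]-3-methyl-3-[1-(trimethylsilyl)ethenyl]cyclopentan-1-one | O=C1CC[C@](C)(C(=C)[Si](C)(C)C)[C@H]1[C@@H](O)CC(Br)=C | intermediate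
8 | (1R,2S,3S)-2-[(1S)-3-bromo-1-hydroxybut-3-en-1-yl]-3-methyl-1-(propan-2-yl)-3-[1-(trimethylsilyl)ethenyl]cyclopentan-1-ol | CC(C)[C@]1(O)CC[C@](C)(C(=C)[Si](C)(C)C)[C@H]1[C@@H](O)CC(Br)=C | intermediate
9 | 4-bromo-1-[(1R,2R,5S)-2-hydroxy-5-methyl-2-(propan-2-yl)-5-[1-(trimethylsilyl)ethenyl]cyclopentyl]pent-4-en-1-one | CC(C)[C@]1(O)CC[C@](C)(C(=C)[Si](C)(C)C)[C@H]1C(=O)CC(Br)=C | intermediate
10 | (1R,2S,3S)-2-[(1R)-3-bromo-1-hydroxybut-3-en-1-yl]-3-methyl-1-(propan-2-yl)-3-[1-(trimethylsilyl)ethenyl]cyclopentan-1-ol | CC(C)[C@]1(O)CC[C@](C)(C(=C)[Si](C)(C)C)[C@H]1[C@H](O)CC(Br)=C | intermediate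
11 | (1R,2S,3S)-2-[(1R)-3-bromo-1-hydroxybut-3-en-1-yl]-3-methyl-1-(propan-2-yl)-3-[2-(trimethylsilyl)oxiran-2-yl]cyclopentan-1-ol, both oxirane epimers | CC(C)[C@]1(O)CC[C@](C)(C2([Si](C)(C)C)CO2)[C@H]1[C@H](O)CC(Br)=C | intermediate
12 | 1-[(1S,2S,3R)-2-[(1R)-3-bromo-1-hydroxybut-3-en-1-yl]-3-hydroxy-1-methyl-3-(propan-2-yl)cyclopentyl]ethan-1-one | CC(C)[C@]1(O)CC[C@](C)(C(C)=O)[C@H]1[C@H](O)CC(Br)=C | intermediate
13 | (1R,3aS,8R,8aS)-1,8-dihydroxy-3a-methyl-6-methylidene-1-(propan-2-yl)octahydroazulen-4(1H)-one | O[C@@H]1CC(=C)CC(=O)[C@@]2(C)CC[C@@](O)(C(C)C)[C@H]12 | intermediate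
14 | (1R,3aS,8R,8aS)-1,8-dihydroxy-3a,6-dimethyl-1-(propan-2-yl)-2,3,3a,7,8,8a-hexahydroazulen-4(1H)-one | O[C@@H]1CC(C)=CC(=O)[C@@]2(C)CC[C@@](O)(C(C)C)[C@H]12 | intermediate
15 | 4-(acetyloxy)-3-methoxybenzoic acid | COc1cc(C(=O)O)ccc1OC(C)=O | starting material
16 | (1R,3aS,8R,8aS)-1-hydroxy-3a,6-dimethyl-4-oxo-1-(propan-2-yl)-1,2,3,3a,4,7,8,8a-octahydroazulen-8-yl 4-(acetyloxy)-3-methoxybenzoate | COc1cc(C(=O)O[C@@H]2CC(C)=CC(=O)[C@@]3(C)CC[C@@](O)(C(C)C)[C@H]23)ccc1OC(C)=O | intermediate
17 | (1R,3aS,8R,8aS)-1-hydroxy-3a,6-dimethyl-4-oxo-1-(propan-2-yl)-1,2,3,3a,4,7,8,8a-octahydroazulen-8-yl 4-hydroxy-3-methoxybenzoate | COc1cc(C(=O)O[C@@H]2CC(C)=CC(=O)[C@@]3(C)CC[C@@](O)(C(C)C)[C@H]23)ccc1O | target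

**Step count and risks**

Total step count: 10. Longest linear sequence: 10 steps (1 to 17); compounds 3, 4 and 15 enter convergently.

Steps most likely to fail:

Step 2. The hindered diisobutylaluminium enolate may add too slowly to the aldehyde, so that enolisation of the β,γ-unsaturated aldehyde or its consumption by residual alane competes and the second bond is not formed in the same pot. The fallback sets out from 4 (with 3): the same copper-catalysed conjugate addition is run, but enolate 6 is quenched with Me3SiCl to isolate the trimethylsilyl enol ether F1. A Mukaiyama aldol addition of F1 to 2 (BF3·OEt2, CH2Cl2, −78 °C) should then form the C8–C8a bond, again anti to the silylvinyl group, and comes back to the route at 7.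

Step 8. Reductive elimination through the eight-membered palladacycle may be slow, so that protodebromination or intermolecular coupling overtakes ring closure. The fallback sets out from 12 and closes the ring by metathesis. Negishi methylation of the vinyl bromide (MeZnCl, Pd(PPh3)4, THF, 50 °C) should give the 2-methylallyl ketone F2. α-Methylenation of its methyl ketone (paraformaldehyde, N-methylanilinium trifluoroacetate, THF, reflux) should give the vinyl ketone F3. Ring-closing metathesis (second-generation Hoveyda–Grubbs catalyst, toluene, 80 °C) should then form the C5=C6 double bond directly and comes back to the route at 14.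

Step 5. Facial selectivity of hydride addition to the boron chelate may be poor or of the opposite sense. The fallback sets out from 8 and omits steps 4 and 5: Mitsunobu reaction of the (1S)-carbinol (4-nitrobenzoic acid, PPh3, DIAD, toluene, 0 °C to rt) should give, with inversion, the (1R)-configured 4-nitrobenzoate F4, and its methanolysis (K2CO3, MeOH, 0 °C) comes back to the route at 10.

**Further compounds**

F1 | step 2 | trimethyl({(3S)-3-methyl-3-[1-(trimethylsilyl)ethenyl]cyclopent-1-en-1-yl}oxy)silane | C=C([Si](C)(C)C)[C@@]1(C)CCC(O[Si](C)(C)C)=C1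
F2 | step 8 | 1-[(1S,2S,3R)-3-hydroxy-2-[(1R)-1-hydroxy-3-methylbut-3-en-1-yl]-1-methyl-3-(propan-2-yl)cyclopentyl]ethan-1-one | CC(C)[C@]1(O)CC[C@](C)(C(C)=O)[C@H]1[C@H](O)CC(C)=C
F3 | step 8 | 1-[(1S,2S,3R)-3-hydroxy-2-[(1R)-1-hydroxy-3-methylbut-3-en-1-yl]-1-methyl-3-(propan-2-yl)cyclopentyl]prop-2-en-1-one | CC(C)[C@]1(O)CC[C@](C)(C(=O)C=C)[C@H]1[C@H](O)CC(C)=C
F4 | step 5 | (1R)-3-bromo-1-[(1S,2R,5S)-2-hydroxy-5-methyl-2-(propan-2-yl)-5-[1-(trimethylsilyl)ethenyl]cyclopentyl]but-3-en-1-yl 4-nitrobenzoate | CC(C)[C@]1(O)CC[C@](C)(C(=C)[Si](C)(C)C)[C@H]1[C@H](OC(=O)c2ccc(cc2)[N+](=O)[O-])CC(Br)=C
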